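The numbers in the tables were computed on assumed constants; the scatter is artificial.

We cannot read the coupling partner: no run measures it and it starts undissolved, so the flask's clock is unknown. Yet the main step (starting material to target) and the over-reaction (target to over-reaction product) both consume it, so dividing one rate by the other cancels [coupling partner], and time with it.

the same everywhere: starting material 10 mM; gas 4.9 mM (held)

| run | second substrate | third substrate | remark | time |
|---|---|---|---|---|
| autumn | 5 equiv | 0.70 equiv | run made earlier |  |
| noon | 5 equiv | 1.1 equiv | run made earlier |  |
| dawn | 7.5 equiv | 0.50 equiv | run made earlier |  |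
| Wednesday's | 5.00 equiv | 0.500 equiv |  | 15 h |
| Sunday's | 5.00 equiv | 0.500 equiv |  | 5.0 h |
| Tuesday's | 5.00 equiv | 0.500 equiv |  | 50 h |

- autumn (time / h: target / %, starting material / %): 0.417: 5.8, 93.6; 0.667: 12.9, 86.9; 1.00: 22.3, 77.9; 1.33: 31.0, 68.4; 2.00: 47.3, 51.9; 3.00: 66.0, 31.0; 5.00: 82.1, 8.8
- noon (time / h: target / %, starting material / %): 0.250: 3.1, 97.1; 0.833: 17.7, 82.2; 1.33: 30.8, 68.5; 2.00: 47.1, 51.4; 3.00: 65.7, 31.6; 4.00: 76.6, 17.6; 5.00: 82.3, 9.1
- dawn (time / h: target / %, starting material / %): 0.417: 6.4, 93.6; 0.833: 17.9, 82.4; 1.33: 31.5, 68.4; 2.50: 57.3, 40.7; 5.00: 82.1, 9.8

(standard deviation of a reading: 0.3 percentage points)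

- at the start none of coupling partner is dissolved
- reactions considered so far: second substrate + coupling partner -> second product; gas <-> coupling partner; coupling partner + target -> over-reaction product; starting material + coupling partner -> target; third substrate <-> dormant form; third substrate + coupling partner -> third product

- which of the two there is more of at the end, Wednesday's (target / over-reaction product)
- which of the two there is more of at the end, Sunday's (target / over-reaction product)
- which of the two there is more of at the end, Tuesday's (target / over-reaction product)
- how much target is there at the end, in percent of the starting material charged: Wednesday's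
- how much target is there at the end, in percent of the starting material charged: Sunday's
- how much target is there at the end, in percent of the starting material charged: Tuesday's

Let a be the fraction of starting material left and τ = −ln a its exposure to the partner; over-reaction product then grows with τ at r times [target]. The autumn run at 5.00 h has τ = 2.43, and the gap to the charge, 9.10%, is over-reaction product. Taking all converted material as target gives r near 0.0599. But target was short by that same growing gap, and putting it back gives 0.0635. This r, the selectivity factor, the over-reaction's rate constant divided by the main step's, is what we carry.

Autumn is not the asked charge, but target at that time reads 82.1%, 82.3% and 82.1% across the three charges, within the scatter of 0.3 percentage points, so we use autumn's reading for Sunday's flask.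

Target is the difference of exp(−rτ) and exp(−τ), divided by one minus r, so late flasks still need τ. Continuing at the last interval's apparent constant, 0.630 h⁻¹, gives τ = 8.73 at 15 h and 61.3% target. But that constant is climbing, from 0.515 h⁻¹ one interval earlier, so this target is too high. Taking the inverse constant as linear in the starting material left and extrapolating to none gives 0.745 h⁻¹. Our target is then 57.0% on Wednesday's, more than the remainder as over-reaction product, and 10.9% on Tuesday's, less than that remainder.

The forecast prints 57% for Wednesday's, 82.2% for Sunday's and 11% for Tuesday's; its choice of the larger is target on Wednesday's, target on Sunday's and over-reaction product on Tuesday's, and it adds: “The 15 h call is moderately safe.” Wednesday's flask holds 53.1% target against 46.9% over-reaction product, Sunday's 82.0% against 9.20%, and Tuesday's 6.74% against 93.3%, so the larger is target on Wednesday's, target on Sunday's and over-reaction product on Tuesday's. Wednesday's target moves by 6 points at a reading of 13.1 h or 17.1 h.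

    second substrate + coupling partner → second product (k = 3.06 × 10⁻⁴ M⁻¹ s⁻¹)
    gas ⇌ coupling partner, rate k2*(csat - [coupling partner]) (kL = 3.23 × 10⁻⁴ s⁻¹)
    coupling partner + target → over-reaction product (k = 0.00357 M⁻¹ s⁻¹)
    starting material + coupling partner → target (k = 0.0553 M⁻¹ s⁻¹)
    third substrate ⇌ dormant form (K = 28.0, k = 3.61 × 10⁻⁴ s⁻¹)
    third substrate + coupling partner → third product (k = 0.00228 M⁻¹ s⁻¹)

At 1.89 h Sunday's flask makes target 18.5 times faster than it uses it up, but by 5.00 h the main step takes the coupling partner just 1.7 times as fast as the over-reaction does, where [starting material] over r times [target] reckons 1.70. Sunday's charge read at 8.0 h, with 0.84% of its starting material left, reckons by the same r to 77.9% target, and that flask holds 77.6%.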